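**Strategy.** Ring labels: A resorcinol ring, B core catechol, C pendant catechol, D mono-phenol ring; C7/C8 are the CH2/CH of the dihydrophenanthrene, C9 the CH bearing ring C, C10 the neighbouring CH2. The seven-membered ring is cut at C8–C(ring D) and C9–C10. One pot builds both from an open biaryl E-stilbene carrying a ring-B diaryl ketone and a ring-D isobutenyl group: a chiral Brønsted acid closes the dihydrophenanthrene by hydroarylation, exploiting that C8 is para to an oxygen of ring B and the attacking ring-D carbon is para to the ring-D oxygen; FeCl3 then closes the seven-membered ring by carbonyl–olefin metathesis. Hydrogenation sets C9; demethylation finishes.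

Key step: step 7

Remark: 1, 2, 4, 6 and the two phosphonium salts are taken as commercial; the antipode of the chiral acid that gives C8 R has to be selected by experiment.

Step 1
Reactants: 1 4-bromo-1,2-dimethoxybenzene; 2 3,4-dimethoxybenzoyl chloride
Product: 3 (2-bromo-4,5-dimethoxyphenyl)(3,4-dimethoxyphenyl)methanone
Conditions: AlCl3, CH2Cl2, 0 → 23 °C
Reagents that add atoms: none
Why: Friedel–Crafts acylation, in which the acylium ion from 2 should enter 1 at the carbon para to one methoxy group and ortho to bromine (the site both substituents direct to), placing the ketone next to the bromide used in step 6.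

Step 2
Reactants: 4 2-bromo-3,5-dimethoxybenzaldehyde
Product: 5 2-bromo-1-ethenyl-3,5-dimethoxybenzene
Conditions: Ph3PCH3Br, KOtBu, THF, 0 → 23 °C
Reagents that add atoms: methyltriphenylphosphonium bromide, C[P+](c1ccccc1)(c1ccccc1)c1ccccc1.[Br-]
Why: Wittig methylenation of the aldehyde should give the terminal styrene that later serves as the Mizoroki–Heck acceptor, the aryl bromide being inert to the ylide.

Step 3
Reactants: 6 3-bromo-5-methoxybenzaldehyde
Product: 7 1-bromo-3-methoxy-5-(2-methylprop-1-en-1-yl)benzene
Conditions: i-PrPPh3I, n-BuLi, THF, −78 → 23 °C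
Reagents that add atoms: isopropyltriphenylphosphonium iodide, CC(C)[P+](c1ccccc1)(c1ccccc1)c1ccccc1.[I-]
Why: Wittig olefination with the non-stabilised isopropylidene ylide should turn the aldehyde into the isobutenyl group, the carbonyl–olefin metathesis partner whose terminus is later lost as acetone.

Step 4
Reactants: 7 1-bromo-3-methoxy-5-(2-methylprop-1-en-1-yl)benzene
Product: 8 2-[3-methoxy-5-(2-methylprop-1-en-1-yl)phenyl]-4,4,5,5-tetramethyl-1,3,2-dioxaborolane
Conditions: B2pin2, Pd(dppf)Cl2 (3 mol %), KOAc, 1,4-dioxane, 90 °C
Reagents that add atoms: bis(pinacolato)diboron, CC1(C)OB(OC1(C)C)B1OC(C)(C)C(C)(C)O1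
Why: Miyaura borylation (oxidative addition of zerovalent palladium into C–Br, acetate-assisted transmetallation from B2pin2, reductive elimination) should give the aryl boronate without touching the hindered alkene.

Step 5
Reactants: 5 2-bromo-1-ethenyl-3,5-dimethoxybenzene; 8 2-[3-methoxy-5-(2-methylprop-1-en-1-yl)phenyl]-4,4,5,5-tetramethyl-1,3,2-dioxaborolane
Product: 9 2-ethenyl-3',4,6-trimethoxy-5'-(2-methylprop-1-en-1-yl)-1,1'-biphenyl
Conditions: Pd(OAc)2 (3 mol %), SPhos, K3PO4, PhMe/H2O, 90 °C
Reagents that add atoms: none
Why: Suzuki–Miyaura coupling, in which the electron-rich biarylphosphine should let palladium insert into the doubly ortho-substituted bromide of 5 and transmetallation from 8 should outrun insertion of the styrene.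

Step 6
Reactants: 9 2-ethenyl-3',4,6-trimethoxy-5'-(2-methylprop-1-en-1-yl)-1,1'-biphenyl; 3 (2-bromo-4,5-dimethoxyphenyl)(3,4-dimethoxyphenyl)methanone
Product: 10 {2-[(E)-2-(3',4,6-trimethoxy-5'-(2-methylprop-1-en-1-yl)-1,1'-biphenyl-2-yl)ethenyl]-4,5-dimethoxyphenyl}(3,4-dimethoxyphenyl)methanone
Conditions: Pd2(dba)3 (2 mol %), P(t-Bu)3·HBF4, Cy2NMe, 1,4-dioxane, 90 °C
Reagents that add atoms: none
Why: Mizoroki–Heck reaction, in which the arylpalladium bromide from 3 should add to the unsubstituted terminus of the vinyl group of 9 and syn β-hydride elimination should give the E-stilbene, the trisubstituted isobutenyl alkene being too hindered to insert.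

Step 7
Reactants: 10 the E-stilbene keto-olefin of step 6
Product: 12 pentacyclic alkene heptamethyl ether (C9=C10; C8 R), via keto dihydrophenanthrene 11 (not isolated)
Conditions: chiral imidodiphosphorimidate Brønsted acid (IDPi, 5 mol %), CH2Cl2, −40 → 0 °C; then FeCl3 (10 mol %), 23 °C, same flask
Reagents that add atoms: none
Why: Proposed new method: the confined chiral acid should protonate the stilbene at C7 to give the C8 benzylic cation as a contact ion pair, and ring D should attack it through its carbon para to OMe in an intramolecular Friedel–Crafts alkylation (6-endo attack of the arene π-bond) that closes the six-membered ring to 11. FeCl3 should then activate the diaryl ketone for a stepwise [2+2] addition of the isobutenyl group and retro-[2+2] loss of acetone from the oxetane, closing the seven-membered ring as the C9=C10 alkene (ring-closing carbonyl–olefin metathesis). The closest known reaction types are the acid-mediated cyclisation of 2-styrylbiaryls to 9-aryl-9,10-dihydrophenanthrenes, the IDPi-catalysed enantioselective intramolecular hydroarylation of olefins by indoles, and the FeCl3-catalysed carbonyl–olefin metathesis of aryl ketones with isobutenyl arenes to phenanthrenes; new here are the enantioselective closure by an alkoxyarene and the seven-membered ring size. The C8 stereocentre (R) is set in the first stage by the chiral counter-anion, which shields one face of the planar cation. Protonation regiochemistry follows cation stability (C8 is para to a ring-B methoxy group, C7 is conjugated to no oxygen); closure para rather than ortho to the ring-D methoxy group follows the usual preference of anisoles; ring C is deactivated by the ketone and ring A cannot reach C8. In the second stage only the C9–C10 orientation of oxetane formation gives a seven-membered ring, so acetone and not an aldehyde is expelled.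

Step 8
Reactants: 12 pentacyclic alkene heptamethyl ether (C9=C10; C8 R)
Product: 13 heptamethyl ether of the target (C8 R, C9 S)
Conditions: H2 (4 bar), Pd/C (10% palladium on carbon), EtOAc, 23 °C
Reagents that add atoms: none
Why: Heterogeneous hydrogenation should add H2 syn to the convex face of the boat-shaped dibenzocycloheptene, where the C8 hydrogen is the flagpole substituent and C7 is pseudo-equatorial, so the new C9–H ends up cis to C8–H and C9 is set as S.

Step 9
Reactants: 13 heptamethyl ether of the target (C8 R, C9 S)
Product: 14 the target heptaphenol (C8 R, C9 S)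
Conditions: BBr3, CH2Cl2, −78 → 23 °C; then H2O
Reagents that add atoms: none
Why: Lewis-acid ether cleavage, in which each ArO–CH3 is complexed by BBr3 and demethylated by bromide (SN2 at methyl) and hydrolysis of the aryl borates should release all seven phenols without touching the benzylic stereocentres.

**Compound list**

1 | 4-bromo-1,2-dimethoxybenzene | COc1ccc(Br)cc1OC | starting material
2 | 3,4-dimethoxybenzoyl chloride | COc1ccc(C(=O)Cl)cc1OC | starting material
3 | (2-bromo-4,5-dimethoxyphenyl)(3,4-dimethoxyphenyl)methanone | COc1ccc(C(=O)c2cc(OC)c(OC)cc2Br)cc1OC | intermediate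
4 | 2-bromo-3,5-dimethoxybenzaldehyde | COc1cc(OC)c(Br)c(C=O)c1 | starting material
5 | 2-bromo-1-ethenyl-3,5-dimethoxybenzene | COc1cc(OC)c(Br)c(C=C)c1 | intermediate
6 | 3-bromo-5-methoxybenzaldehyde | COc1cc(Br)cc(C=O)c1 | starting material
7 | 1-bromo-3-methoxy-5-(2-methylprop-1-en-1-yl)benzene | COc1cc(Br)cc(C=C(C)C)c1 | intermediate
8 | 2-[3-methoxy-5-(2-methylprop-1-en-1-yl)phenyl]-4,4,5,5-tetramethyl-1,3,2-dioxaborolane | COc1cc(C=C(C)C)cc(B2OC(C)(C)C(C)(C)O2)c1 | intermediate
9 | 2-ethenyl-3',4,6-trimethoxy-5'-(2-methylprop-1-en-1-yl)-1,1'-biphenyl | COc1cc(OC)c(-c2cc(OC)cc(C=C(C)C)c2)c(C=C)c1 | intermediate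
10 | {2-[(E)-2-(3',4,6-trimethoxy-5'-(2-methylprop-1-en-1-yl)-1,1'-biphenyl-2-yl)ethenyl]-4,5-dimethoxyphenyl}(3,4-dimethoxyphenyl)methanone | COc1cc(OC)c(-c2cc(OC)cc(C=C(C)C)c2)c(/C=C/c2cc(OC)c(OC)cc2C(=O)c2ccc(OC)c(OC)c2)c1 | intermediate
11 | {4,5-dimethoxy-2-[(9R)-2,4,6-trimethoxy-8-(2-methylprop-1-en-1-yl)-9,10-dihydrophenanthren-9-yl]phenyl}(3,4-dimethoxyphenyl)methanone (C8 R) | COc1cc(OC)c2c(c1)C[C@H](c1cc(OC)c(OC)cc1C(=O)c1ccc(OC)c(OC)c1)c1c(C=C(C)C)cc(OC)cc1-2 | intermediate
12 | pentacyclic alkene: the dihydrophenanthrene of 11 with phenanthrene C-8 joined through a =CH– unit (C10) to the former ketone carbon (C9, bearing the 3,4-dimethoxyphenyl group and ring B), forming the dibenzo[a,d]cycloheptene ring; seven OMe groups; C8 R | COc1cc(OC)c2c(c1)C[C@@H]1c3cc(OC)c(OC)cc3C(c3ccc(OC)c(OC)c3)=Cc3cc(OC)cc-2c31 | intermediate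
13 | heptamethyl ether of the target: 12 with C9=C10 saturated; C8 R, C9 S, the two methine hydrogens cis | COc1cc(OC)c2c(c1)C[C@@H]1c3cc(OC)c(OC)cc3[C@H](c3ccc(OC)c(OC)c3)Cc3cc(OC)cc-2c31 | intermediate
14 | target heptaphenol (C8 R, C9 S) | Oc1cc(O)c2c(c1)C[C@@H]1c3cc(O)c(O)cc3[C@H](c3ccc(O)c(O)c3)Cc3cc(O)cc-2c31 | target

**Totals.** Total step count: 9. Longest linear sequence: 7 steps (6 → 7 → 8 → 9 → 10 → 12 → 13 → 14; steps 3 to 9).

**Steps most likely to fail**

Step 7 (Proposed new method). What may go wrong: weak facial discrimination in the ion-pair cyclisation, competing closure at the ring-D carbon ortho to the methoxy group, or diversion of the metathesis stage into a carbonyl-ene reaction with no seven-membered closure. Fallback with known chemistry, setting out from 10 and returning at 12: CF3SO3H-catalysed hydroarylation of 10 (CH2Cl2, 0 °C) should give the racemic keto dihydrophenanthrene F1. Oxidative cleavage of its isobutenyl group (OsO4 cat., NaIO4, 2,6-lutidine, dioxane/H2O) should give the keto aldehyde F2. Intramolecular McMurry coupling (TiCl4, Zn, pyridine, THF, reflux) should close the seven-membered ring to the racemic alkene F3. Separation of the enantiomers of F3 by preparative chromatography on a chiral stationary phase delivers 12.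

Step 8. What may go wrong: hydrogen delivery to the concave face, or to both faces, giving the C9 epimer. Fallback, setting out from 12 and returning at 13: substrate control is replaced by reagent control, using homogeneous hydrogenation with a cationic iridium complex of a chiral phosphinooxazoline, [Ir(cod)(P,N)]BArF, under H2 (50 bar) in CH2Cl2, with the ligand antipode chosen to override the substrate bias; this makes no new compound (F0).

Step 6. What may go wrong: slow insertion of the hindered styrene, attack of the arylpalladium intermediate on its own ketone, or double-bond migration. Fallback, setting out from 9 and returning at 10: cross-metathesis of the vinyl group of 9 with vinylboronic acid pinacol ester ((H2IMes)(PCy3)Cl2Ru=CHPh, CH2Cl2, 40 °C) should give the E-alkenyl boronate F4, which is joined to 3 by Suzuki–Miyaura coupling (Pd(OAc)2, SPhos, K3PO4, PhMe/H2O, 80 °C) to give 10.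

Further compounds
F1 | step 7 | racemic keto dihydrophenanthrene (racemic 11) | COc1cc(OC)c2c(c1)CC(c1cc(OC)c(OC)cc1C(=O)c1ccc(OC)c(OC)c1)c1c(C=C(C)C)cc(OC)cc1-2
F2 | step 7 | racemic keto aldehyde (F1 with the isobutenyl group cleaved to CHO) | COc1cc(OC)c2c(c1)CC(c1cc(OC)c(OC)cc1C(=O)c1ccc(OC)c(OC)c1)c1c(C=O)cc(OC)cc1-2
F3 | step 7 | racemic alkene (racemic 12) | COc1cc(OC)c2c(c1)CC1c3cc(OC)c(OC)cc3C(c3ccc(OC)c(OC)c3)=Cc3cc(OC)cc-2c31
F0 | step 8 | none | none
F4 | step 6 | 2-[(E)-2-(3',4,6-trimethoxy-5'-(2-methylprop-1-en-1-yl)-1,1'-biphenyl-2-yl)ethenyl]-4,4,5,5-tetramethyl-1,3,2-dioxaborolane | COc1cc(OC)c(-c2cc(OC)cc(C=C(C)C)c2)c(/C=C/B2OC(C)(C)C(C)(C)O2)c1
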